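**Plan**

Side-chain atoms are C1'–C7', counted from the ether carbon; the same atoms keep these locants in every precursor.
1. Retrosynthesis cuts the aryl ether bond O7–C1' (isofraxidin 9 + epoxy alcohol 8), then the two oxirane bonds C2'–O and C3'–O (dienediol 7), then C4'–C5' (allylic bromide 3 + alkynol 4).
2. Enabling feature: the only stereocentres, C2' and C3', are the two carbons of a trisubstituted oxirane directly beside the C1' oxygen, so the side chain is the epoxide of an E-trisubstituted primary allylic alcohol.
3. Forward: the C10 chain is built from prenyl acetate 1 (allylic oxidation, bromination, copper-catalysed alkynylation, trans-reduction), the oxirane (the only ring made) closes in step 5, and the intact coumarin (rings A and B of 9) is attached last.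
4. Stereochemistry: 2'E comes from the SeO2 oxidation and 5'E from hydroxyl-directed hydroalumination. C2' and C3' are set together by D-(−)-diethyl tartrate in the titanium-catalysed epoxidation, and no later step touches them.

Key step: step 5

Remark: D-(−)-diethyl tartrate [diethyl (2S,3S)-tartrate, CCOC(=O)[C@@H](O)[C@H](O)C(=O)OCC] is used only as a substoichiometric chiral ligand and leaves no atoms in any product, so it appears on the Conditions line and carries no compound number.

**Route**

Step 1
Reactants: 1 prenyl acetate (3-methylbut-2-en-1-yl acetate)
Product: 2 (E)-4-hydroxy-3-methylbut-2-en-1-yl acetate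
Conditions: SeO2 (10 mol%), tBuOOH, salicylic acid (10 mol%), CH2Cl2, rt
Reagents that add atoms: selenium dioxide, O=[Se]=O (transfers the oxygen); tert-butyl hydroperoxide, CC(C)(C)OO (terminal oxygen source that regenerates it)
Why: Riley allylic oxidation in its catalytic tBuOOH variant, in which an ene reaction of SeO2 followed by a [2,3]-sigmatropic shift should hydroxylate selectively the methyl group trans to the acetoxymethyl chain, fixing the E geometry of the future C2'=C3' alkene while the acetate stays inert.

Step 2
Reactants: 2 (E)-4-hydroxy-3-methylbut-2-en-1-yl acetate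
Product: 3 (E)-4-bromo-3-methylbut-2-en-1-yl acetate
Conditions: CBr4, PPh3, CH2Cl2, 0 °C
Reagents that add atoms: carbon tetrabromide, BrC(Br)(Br)Br
Why: Appel reaction, in which bromide displaces the primary allylic alkoxyphosphonium group in an SN2 sense under neutral conditions that should preserve both the acetate and the E alkene.

Step 3
Reactants: 3 (E)-4-bromo-3-methylbut-2-en-1-yl acetate; 4 2-methylbut-3-yn-2-ol
Product: 5 (E)-7-hydroxy-3,7-dimethyloct-2-en-5-yn-1-yl acetate
Conditions: CuI (10 mol%), nBu4NCl (10 mol%), K2CO3, DMF, rt
Reagents that add atoms: none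
Why: Copper-catalysed allylation of a terminal alkyne under solid–liquid phase-transfer conditions, in which the alkynylcopper RC≡CCu formed from 4 should attack the unhindered primary carbon of the allylic bromide to form C4'–C5', the mild carbonate base tolerating the acetate and the free tertiary hydroxyl.

Step 4
Reactants: 5 (E)-7-hydroxy-3,7-dimethyloct-2-en-5-yn-1-yl acetate
Product: 7 (2E,5E)-3,7-dimethylocta-2,5-diene-1,7-diol, via (E)-3,7-dimethyloct-2-en-5-yne-1,7-diol 6 (not isolated)
Conditions: LiAlH4, THF, 0 °C then reflux; H2O quench
Reagents that add atoms: none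
Why: LiAlH4 first reduces the acetate (ester reduction, giving 6 as its aluminium alkoxide), and on heating the tertiary propargylic alkoxide bound as an R–O–AlH3Li aluminate should deliver hydride across the alkyne in an anti sense (trans-hydroalumination of propargylic alcohols), so that protonolysis gives the 5'E alkene and the isolated C2'=C3' alkene is untouched.

Step 5
Reactants: 7 (2E,5E)-3,7-dimethylocta-2,5-diene-1,7-diol
Product: 8 (E)-5-[(2R,3R)-3-(hydroxymethyl)-2-methyloxiran-2-yl]-2-methylpent-3-en-2-ol
Conditions: Ti(OiPr)4 (20 mol%), D-(−)-diethyl tartrate (24 mol%), tBuOOH (anhydrous, in decane), 4 Å molecular sieves, CH2Cl2, −20 °C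
Reagents that add atoms: tert-butyl hydroperoxide, CC(C)(C)OO
Why: Katsuki–Sharpless asymmetric epoxidation: the primary allylic alkoxide of 7 and tert-butylperoxide exchange onto one titanium of the dimeric complex [Ti(DET)(OiPr)2]2, and the distal peroxide oxygen is passed to the C2'=C3' π bond in one concerted, spiro-type oxygen-atom transfer. The closest precedent is the epoxidation of geraniol and other E-trisubstituted primary allylic alcohols, the best substrate class for this catalyst. The oxirane, the only ring formed, closes by this concerted syn addition with both C–O bonds made at once (a formal [2+1] closure), so the E geometry of the alkene becomes the trans relationship of C1' and C4' on the ring. Both new stereocentres, C2' (oxirane CH) and C3' (methyl-bearing oxirane carbon), are set together by the tartrate-controlled choice of alkene face: D-(−)-diethyl tartrate is expected to give the (2R,3R) oxirane, the mirror image of the (2S,3S) epoxide that geraniol gives with L-(+)-diethyl tartrate, the substituent priority order being the same in both cases. The step needs site selectivity over the C5'=C6' alkene and must leave the product unopened: only the primary hydroxyl holds an alkene within reach of the titanium-bound peroxide, whereas the C7' hydroxyl is tertiary, a hindered ligand and a very slow substrate, and the sieve-assisted substoichiometric protocol at −20 °C limits Lewis-acid opening of the epoxy alcohol.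

Step 6
Reactants: 8 (E)-5-[(2R,3R)-3-(hydroxymethyl)-2-methyloxiran-2-yl]-2-methylpent-3-en-2-ol; 9 isofraxidin (7-hydroxy-6,8-dimethoxy-2H-chromen-2-one)
Product: 10 7-{[(2R,3R)-3-[(E)-4-hydroxy-4-methylpent-2-en-1-yl]-3-methyloxiran-2-yl]methoxy}-6,8-dimethoxy-2H-chromen-2-one (the target, CNP0325711.2)
Conditions: PPh3, DIAD, THF, 0 °C to rt
Reagents that add atoms: none
Why: Mitsunobu etherification, in which the acidic 7-hydroxyl of 9 is alkylated by the primary alkoxyphosphonium derivative of 8 at C1' (not a stereocentre), the tertiary hydroxyl being too hindered to be activated and the neutral conditions expected to spare the oxirane, its (2R,3R) configuration and the lactone.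

**Compound list**

1 | prenyl acetate (3-methylbut-2-en-1-yl acetate) | CC(C)=CCOC(C)=O | starting material
2 | (E)-4-hydroxy-3-methylbut-2-en-1-yl acetate | OC/C(C)=C/COC(C)=O | intermediate
3 | (E)-4-bromo-3-methylbut-2-en-1-yl acetate | BrC/C(C)=C/COC(C)=O | intermediate
4 | 2-methylbut-3-yn-2-ol | CC(C)(O)C#C | starting material
5 | (E)-7-hydroxy-3,7-dimethyloct-2-en-5-yn-1-yl acetate | CC(C)(O)C#CC/C(C)=C/COC(C)=O | intermediate
6 | (E)-3,7-dimethyloct-2-en-5-yne-1,7-diol | CC(C)(O)C#CC/C(C)=C/CO | intermediate (not isolated)
7 | (2E,5E)-3,7-dimethylocta-2,5-diene-1,7-diol | CC(C)(O)/C=C/C/C(C)=C/CO | intermediate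
8 | (E)-5-[(2R,3R)-3-(hydroxymethyl)-2-methyloxiran-2-yl]-2-methylpent-3-en-2-ol | OC[C@H]1O[C@]1(C)C/C=C/C(C)(C)O | intermediate
9 | isofraxidin (7-hydroxy-6,8-dimethoxy-2H-chromen-2-one) | COc1cc2ccc(=O)oc2c(OC)c1O | starting material
10 | 7-{[(2R,3R)-3-[(E)-4-hydroxy-4-methylpent-2-en-1-yl]-3-methyloxiran-2-yl]methoxy}-6,8-dimethoxy-2H-chromen-2-one | COc1cc2ccc(=O)oc2c(OC)c1OC[C@H]1O[C@]1(C)C/C=C/C(C)(C)O | target

**Step count**

Total step count: 6. Longest linear sequence: 6 steps (1 to 10); 4 and 9 enter as purchased materials in steps 3 and 6.

**Steps most likely to fail**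

Step 3. The allylic substitution may lose regiocontrol (attack at the γ-carbon with allylic transposition), and the base may move the skipped enyne into conjugation. The fallback sets out from bromide 3 and alkynol 4 and replaces the alkynyl nucleophile by an alkenyl one that already carries the 5'E geometry. Radical hydrostannation of 4 (Bu3SnH, AIBN, 80 °C) should give (E)-2-methyl-4-(tributylstannyl)but-3-en-2-ol F1. Stille coupling of F1 with 3 (Pd2(dba)3 as the zerovalent palladium source, P(2-furyl)3, THF, rt to 50 °C) should join C4'–C5' at the primary allyl terminus to give (2E,5E)-7-hydroxy-3,7-dimethylocta-2,5-dien-1-yl acetate F2. Methanolysis (K2CO3, MeOH) then returns to the route at diol 7, so steps 3 and 4 are both bypassed.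

Step 4. Hydroalumination of the hindered tertiary propargylic alkoxide may stall, or the doubly activated C4' methylene system may isomerise or be over-reduced at reflux. The fallback sets out from enyne acetate 5 and replaces hydride reduction by hydrosilylation and protodesilylation. Methanolysis (K2CO3, MeOH) gives enynediol 6, isolated this time. Trans-hydrosilylation catalysed by [Cp*Ru(MeCN)3]PF6 with BnMe2SiH (CH2Cl2, rt) should give (2E,5Z)-5-[benzyl(dimethyl)silyl]-3,7-dimethylocta-2,5-diene-1,7-diol F3; silicon is expected distal to the hydroxyl, and the regiochemistry is immaterial. Protodesilylation with TBAF in THF replaces silicon by hydrogen with retention of geometry and rejoins the route at diol 7.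

Step 5. The tertiary hydroxyl, or the diol acting as a bridging ligand, may compete for titanium, which would slow turnover and erode enantioselectivity; the Lewis acid may also open the epoxy alcohol. The fallback sets out from diol 7 and isofraxidin 9 and moves to reagent-controlled epoxidation after etherification. Mitsunobu coupling (PPh3, DIAD, THF) at the primary allylic hydroxyl should give 7-{[(2E,5E)-7-hydroxy-3,7-dimethylocta-2,5-dien-1-yl]oxy}-6,8-dimethoxy-2H-chromen-2-one F4. Shi epoxidation with the D-fructose-derived ketone (KHSO5, K2CO3 buffer, MeCN/dimethoxymethane–H2O, 0 °C) is then expected to oxidise the more electron-rich trisubstituted C2'=C3' alkene in preference to the disubstituted C5'=C6' alkene and the electron-poor coumarin alkene. The spiro transition-state model, which gives R,R epoxides from other E-trisubstituted alkenes, predicts the (2'R,3'R) oxirane, and the route is rejoined at target 10.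

**Further compounds**

F1 | step 3 | (E)-2-methyl-4-(tributylstannyl)but-3-en-2-ol | CCCC[Sn](CCCC)(CCCC)/C=C/C(C)(C)O
F2 | step 3 | (2E,5E)-7-hydroxy-3,7-dimethylocta-2,5-dien-1-yl acetate | CC(C)(O)/C=C/C/C(C)=C/COC(C)=O
F3 | step 4 | (2E,5Z)-5-[benzyl(dimethyl)silyl]-3,7-dimethylocta-2,5-diene-1,7-diol | CC(C)(O)/C=C(/C/C(C)=C/CO)[Si](C)(C)Cc1ccccc1
F4 | step 5 | 7-{[(2E,5E)-7-hydroxy-3,7-dimethylocta-2,5-dien-1-yl]oxy}-6,8-dimethoxy-2H-chromen-2-one | COc1cc2ccc(=O)oc2c(OC)c1OC/C=C(\C)C/C=C/C(C)(C)O
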